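**Retrosynthetic overview**
1. Target ⇒ aryl acid 30 + diol 24 (late acylation of the secondary hydroxyl at C-6); the acrylate comes from aldehyde 22 by Wittig olefination.
2. Ring B (2H-pyran: O-2, C-1, C-8a, C-4a, C-4, C-3) ⇒ 6-endo oxa-Michael closure of the C-1 oxygen onto an alkyne attached by Sonogashira coupling to iodo enone 17; it is formed after ring A.
3. Ring A (carbocycle C-4a, C-5, C-6, C-7, C-8, C-8a) ⇒ key disconnection between the ring CH2 (C-5) and the oxygen-bearing CH (C-6): intramolecular vinylogous Mukaiyama aldol of keto lactol 14, with C-6 as an oxocarbenium carbon inside a temporary 1,3-dioxolane that ties the cis oxygens on C-6 and C-7.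
4. Enabling feature: the C-8 carbonyl of ring A lies between the quaternary carbinol carbon C-7 and the fully substituted C-8a=C-4a olefin, so it can enolise only through the methyl group on C-4a (the future C-5), which is 1,6-related to C-6; the cis C-6/C-7 diol allows the temporary acetal ring.
5. Precursor 14 ⇒ Seebach aldol of lactic acid dioxolanone 10 (sets C-7) with iodo enal 7 (from but-2-yn-1-ol by anti-carbomagnesiation). Ring order: temporary dioxolane, ring A (key step), ring B; the dioxolane is cleaved in step 11.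

Key step: step 8

Remark: the carbinol carbon made in step 5 and the lactol carbon made in step 6 are carried as epimer mixtures (both are erased in steps 7 and 8) and are left undefined in the SMILES of 12–15.

**Step 1**
Reactants: 1 but-2-yn-1-ol; 2 vinylmagnesium chloride
Product: 4 (2Z)-2-ethenyl-3-iodobut-2-en-1-ol, via magnesium chelate 3 (not isolated)
Conditions: CH2=CHMgCl (3.5 equiv), THF/cyclohexane, reflux; then I2, THF, −78 °C → rt; aq. NH4Cl
Reagents that add atoms: iodine II
Why: Alkoxide-directed anti-carbomagnesiation of a propargylic alcohol (Duboudin–Fallis reaction) should put the vinyl group on the alkyne carbon next to CH2O and magnesium on the distal carbon inside a five-membered chelate, and iodinolysis with retention should give the tetrasubstituted olefin with iodine cis to CH2OH and vinyl cis to the methyl group.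

**Step 2**
Reactants: 4 (2Z)-2-ethenyl-3-iodobut-2-en-1-ol
Product: 5 tert-butyl{[(2Z)-2-ethenyl-3-iodobut-2-en-1-yl]oxy}diphenylsilane
Conditions: t-BuPh2SiCl, imidazole, DMF, rt
Reagents that add atoms: tert-butyl(chloro)diphenylsilane CC(C)(C)[Si](Cl)(c1ccccc1)c1ccccc1
Why: Imidazole-mediated silylation of a primary alcohol; the bulky, weakly basic silyl ether oxygen should survive steps 3–9 and should not trap the oxocarbenium ion of step 8.

**Step 3**
Reactants: 5 tert-butyl{[(2Z)-2-ethenyl-3-iodobut-2-en-1-yl]oxy}diphenylsilane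
Product: 7 (2E)-2-{[tert-butyl(diphenyl)silyl]oxymethyl}-3-iodobut-2-enal, via vicinal diol 6 (not isolated)
Conditions: OsO4 (2 mol%), NaIO4 (4 equiv), 2,6-lutidine, dioxane/H2O (3:1), rt
Reagents that add atoms: sodium periodate [Na+].[O-]I(=O)(=O)=O
Why: Lemieux–Johnson oxidative cleavage should be selective for the monosubstituted vinyl group, because the tetrasubstituted iodo-olefin is too hindered and electron-poor for OsO4, so the olefin geometry is untouched.

**Step 4**
Reactants: 8 (2S)-2-hydroxypropanoic acid; 9 2,2-dimethylpropanal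
Product: 10 (2S,5S)-2-tert-butyl-5-methyl-1,3-dioxolan-4-one
Conditions: TsOH·H2O (cat.), H2SO4 (cat.), pentane, reflux (Dean–Stark); recrystallisation (Et2O/pentane, −78 °C)
Reagents that add atoms: none
Why: Acid-catalysed acetalisation of an α-hydroxy acid with water removal (Seebach dioxolanone formation) should give mainly the cis-2,5-disubstituted dioxolanone, purified by crystallisation, with the lactic acid stereocentre unchanged.

**Step 5**
Reactants: 10 (2S,5S)-2-tert-butyl-5-methyl-1,3-dioxolan-4-one; 7 (2E)-2-{[tert-butyl(diphenyl)silyl]oxymethyl}-3-iodobut-2-enal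
Product: 12 (2S,5R)-2-tert-butyl-5-[(2E)-2-{[tert-butyl(diphenyl)silyl]oxymethyl}-1-hydroxy-3-iodobut-2-en-1-yl]-5-methyl-1,3-dioxolan-4-one (both carbinol epimers), via lithium enolate 11 (not isolated)
Conditions: LiN(i-Pr)2 (1.05 equiv), THF, −78 °C; then 7, −78 °C; aq. NH4Cl
Reagents that add atoms: none
Why: Aldol addition under Seebach's self-regeneration of stereocentres: the planar enolate should be attacked by the aldehyde (1,2-addition) on the face opposite to the tert-butyl group, so the new quaternary carbon (C-7 of the target) keeps the spatial arrangement of (S)-lactic acid, while the secondary carbinol configuration is irrelevant because it is oxidised in step 7.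

**Step 6**
Reactants: 12 (2S,5R)-2-tert-butyl-5-[(2E)-2-{[tert-butyl(diphenyl)silyl]oxymethyl}-1-hydroxy-3-iodobut-2-en-1-yl]-5-methyl-1,3-dioxolan-4-one
Product: 13 (2S,5R)-2-tert-butyl-5-[(2E)-2-{[tert-butyl(diphenyl)silyl]oxymethyl}-1-hydroxy-3-iodobut-2-en-1-yl]-5-methyl-1,3-dioxolan-4-ol (epimers at the carbinol and lactol carbons)
Conditions: i-Bu2AlH (2.2 equiv), CH2Cl2, −78 °C; aq. potassium sodium tartrate
Reagents that add atoms: none
Why: Partial reduction of the activated (acylal-type) lactone to the lactol should stop at the tetrahedral aluminate at −78 °C; one equivalent of hydride is consumed by the free hydroxyl and no ester is present.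

**Step 7**
Reactants: 13 (2S,5R)-2-tert-butyl-5-[(2E)-2-{[tert-butyl(diphenyl)silyl]oxymethyl}-1-hydroxy-3-iodobut-2-en-1-yl]-5-methyl-1,3-dioxolan-4-ol
Product: 14 (2E)-1-[(2S,4S)-2-tert-butyl-5-hydroxy-4-methyl-1,3-dioxolan-4-yl]-2-{[tert-butyl(diphenyl)silyl]oxymethyl}-3-iodobut-2-en-1-one (both lactol epimers)
Conditions: MnO2 (activated, excess), CH2Cl2, rt
Reagents that add atoms: none
Why: MnO2 oxidation is selective for the allylic alcohol and should leave the non-allylic lactol untouched, giving the ketone whose only enolisable hydrogens are those of the γ-methyl group.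

**Step 8**
Reactants: 14 (2E)-1-[(2S,4S)-2-tert-butyl-5-hydroxy-4-methyl-1,3-dioxolan-4-yl]-2-{[tert-butyl(diphenyl)silyl]oxymethyl}-3-iodobut-2-en-1-one
Product: 17 (2R,3aS,7aS)-2-tert-butyl-5-{[tert-butyl(diphenyl)silyl]oxymethyl}-6-iodo-3a-methyl-7,7a-dihydro-1,3-benzodioxol-4(3aH)-one (cis-fused), via silyl dienol ether 15 (not isolated), via dioxolanylium triflate 16 (not isolated)
Conditions: i-Pr2NEt (2.5 equiv), Me3SiOTf (3.5 equiv), CH2Cl2, −78 → 0 °C; aq. NaHCO3
Reagents that add atoms: none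
Why: Me3SiOTf/i-Pr2NEt should silylate the lactol and soft-enolise the ketone, whose only acidic hydrogens are on the γ-methyl group (the carbinol carbon on the other side is quaternary and the α-carbon is fully substituted), to give silyl dienol ether 15; excess Me3SiOTf then ionises the anomeric silyloxy group to the five-membered oxocarbenium ion 16, which the diene terminus attacks intramolecularly before desilylation to the enone. The closest known reaction types are the vinylogous Mukaiyama aldol addition to cyclic oxocarbenium ions made from lactol derivatives (C-glycosylation, couplings of 4-acyloxy-1,3-dioxolanes) and the one-pot Me3SiOTf/amine enol silane formation–Mukaiyama addition to acetals. Ring A closes in a 6-(enolendo)-exo-trig mode, the s-cis diene terminus and the oxocarbenium carbon being 1,6-related. The new stereocentre (C-6, the later acyloxy carbon) is controlled by the temporary dioxolane: the quaternary C-7 holds the tether on one face of the flat oxocarbenium ring, so the methylene carbon can bond only to that face, which gives the cis-fused bicycle and thus the cis C-6/C-7 oxygens with C-6 as S. The step needs γ- over α-attack and C- over O-capture of the cation: α-attack would give a cyclobutane, and the only nearby oxygen is the bulky silyl ether, whose acetal formation would be reversible whereas C–C bond formation is not.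

**Step 9**
Reactants: 17 (2R,3aS,7aS)-2-tert-butyl-5-{[tert-butyl(diphenyl)silyl]oxymethyl}-6-iodo-3a-methyl-7,7a-dihydro-1,3-benzodioxol-4(3aH)-one; 18 3,3-diethoxyprop-1-yne
Product: 19 (2R,3aS,7aS)-2-tert-butyl-5-{[tert-butyl(diphenyl)silyl]oxymethyl}-6-(3,3-diethoxyprop-1-yn-1-yl)-3a-methyl-7,7a-dihydro-1,3-benzodioxol-4(3aH)-one
Conditions: PdCl2(PPh3)2 (5 mol%), CuI (10 mol%), Et3N, THF, rt
Reagents that add atoms: none
Why: Sonogashira coupling of a β-iodo enone (fast oxidative addition) with a terminal alkyne under amine conditions should leave both acetals and the silyl ether intact.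

**Step 10**
Reactants: 19 (2R,3aS,7aS)-2-tert-butyl-5-{[tert-butyl(diphenyl)silyl]oxymethyl}-6-(3,3-diethoxyprop-1-yn-1-yl)-3a-methyl-7,7a-dihydro-1,3-benzodioxol-4(3aH)-one
Product: 21 6,7-O-[(R)-2,2-dimethylpropylidene] acetal of (6S,7S)-3-(diethoxymethyl)-6,7-dihydroxy-7-methyl-6,7-dihydro-1H-isochromen-8(5H)-one, via primary alcohol 20 (not isolated)
Conditions: Bu4NF (1.2 equiv), THF, 0 °C → rt
Reagents that add atoms: none
Why: Fluoride desilylation frees the primary alkoxide, which should add in a 6-endo-dig oxa-Michael (1,6-conjugate) fashion to the alkyne carbon remote from the ring, the only position activated by the enone (the acetal substituent offers no competing acceptor), to give the 2H-pyran whose dienol ether is conjugated to the ketone.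

**Step 11**
Reactants: 21 6,7-O-[(R)-2,2-dimethylpropylidene] acetal of (6S,7S)-3-(diethoxymethyl)-6,7-dihydroxy-7-methyl-6,7-dihydro-1H-isochromen-8(5H)-one
Product: 22 (6S,7S)-6,7-dihydroxy-7-methyl-8-oxo-5,6,7,8-tetrahydro-1H-isochromene-3-carbaldehyde
Conditions: CF3CO2H/H2O/THF (4:1:1), 0 °C → rt
Reagents that add atoms: water O
Why: Acid-catalysed acetal hydrolysis should remove the diethyl acetal and the temporary 2,2-dimethylpropylidene acetal in one operation; the push–pull dienol ether (a doubly vinylogous ester) and the tertiary α-ketol should tolerate aqueous acid and no stereocentre is touched.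

**Step 12**
Reactants: 22 (6S,7S)-6,7-dihydroxy-7-methyl-8-oxo-5,6,7,8-tetrahydro-1H-isochromene-3-carbaldehyde; 23 tert-butyl (triphenylphosphoranylidene)acetate
Product: 24 tert-butyl (2E)-3-[(6S,7S)-6,7-dihydroxy-7-methyl-8-oxo-5,6,7,8-tetrahydro-1H-isochromen-3-yl]prop-2-enoate
Conditions: CH2Cl2, rt
Reagents that add atoms: none
Why: Wittig olefination with a stabilised ylide is E-selective, chemoselective for the aldehyde over the deactivated hindered ketone, and neutral enough for the free diol.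

**Step 13**
Reactants: 25 5-methylbenzene-1,2,3-triol; 26 dichlorodiphenylmethane
Product: 27 6-methyl-2,2-diphenyl-1,3-benzodioxol-4-ol
Conditions: neat, 170 °C
Reagents that add atoms: none
Why: Diphenylmethylene ketal formation on a vicinal pair of phenols; the triol is symmetric, so either adjacent pair gives the same product and one phenol stays free.

**Step 14**
Reactants: 27 6-methyl-2,2-diphenyl-1,3-benzodioxol-4-ol
Product: 28 4-hydroxy-6-methyl-2,2-diphenyl-1,3-benzodioxole-5-carbaldehyde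
Conditions: MgCl2, Et3N, (CH2O)n, MeCN, reflux; aq. HCl
Reagents that add atoms: formaldehyde (as paraformaldehyde) C=O
Why: Magnesium-mediated ortho-formylation of a phenol (Casnati–Skattebøl reaction) delivers the formyl group only ortho to the free hydroxyl, and the single free ortho position is the one between OH and CH3.

**Step 15**
Reactants: 28 4-hydroxy-6-methyl-2,2-diphenyl-1,3-benzodioxole-5-carbaldehyde
Product: 29 4-methoxy-6-methyl-2,2-diphenyl-1,3-benzodioxole-5-carbaldehyde
Conditions: MeI, K2CO3, DMF, 40 °C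
Reagents that add atoms: iodomethane CI
Why: Williamson O-methylation of the only free phenol.

**Step 16**
Reactants: 29 4-methoxy-6-methyl-2,2-diphenyl-1,3-benzodioxole-5-carbaldehyde
Product: 30 4-methoxy-6-methyl-2,2-diphenyl-1,3-benzodioxole-5-carboxylic acid
Conditions: NaClO2, NaH2PO4, 2-methylbut-2-ene, t-BuOH/H2O, rt
Reagents that add atoms: sodium chlorite [Na+].[O-]Cl=O
Why: Pinnick oxidation converts the hindered aryl aldehyde to the acid under buffered conditions that the ketal should survive, with 2-methylbut-2-ene as hypochlorite scavenger.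

**Step 17**
Reactants: 30 4-methoxy-6-methyl-2,2-diphenyl-1,3-benzodioxole-5-carboxylic acid; 24 tert-butyl (2E)-3-[(6S,7S)-6,7-dihydroxy-7-methyl-8-oxo-5,6,7,8-tetrahydro-1H-isochromen-3-yl]prop-2-enoate
Product: 32 (6S,7S)-3-[(1E)-3-tert-butoxy-3-oxoprop-1-en-1-yl]-7-hydroxy-7-methyl-8-oxo-5,6,7,8-tetrahydro-1H-isochromen-6-yl 4-methoxy-6-methyl-2,2-diphenyl-1,3-benzodioxole-5-carboxylate, via acid chloride 31 (not isolated)
Conditions: 30, 1-chloro-N,N,2-trimethylprop-1-en-1-amine, CH2Cl2, 0 °C → rt; then 24, pyridine, DMAP (0.3 equiv), CH2Cl2, 0 °C → rt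
Reagents that add atoms: none
Why: Neutral acid chloride formation (Ghosez reagent) followed by DMAP-catalysed acylation should occur at the secondary hydroxyl because the tertiary one is far more hindered; the weak base pyridine is chosen to avoid vinylogous β-elimination of the new ester.

**Step 18**
Reactants: 32 (6S,7S)-3-[(1E)-3-tert-butoxy-3-oxoprop-1-en-1-yl]-7-hydroxy-7-methyl-8-oxo-5,6,7,8-tetrahydro-1H-isochromen-6-yl 4-methoxy-6-methyl-2,2-diphenyl-1,3-benzodioxole-5-carboxylate
Product: 33 (2E)-3-[(6S,7S)-6-[(3,4-dihydroxy-2-methoxy-6-methylbenzoyl)oxy]-7-hydroxy-7-methyl-8-oxo-5,6,7,8-tetrahydro-1H-isochromen-3-yl]prop-2-enoic acid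
Conditions: CF3CO2H/CH2Cl2/H2O (10:10:1), 0 °C → rt
Reagents that add atoms: none
Why: Acidolysis should cleave the tert-butyl ester (via the tert-butyl cation) and hydrolyse the diphenylmethylene ketal (via the diaryl oxocarbenium ion) in one step, under conditions in which the dienol ether, the hindered aryl ester and the E olefin are expected to be stable.

**Compound list**
1 | but-2-yn-1-ol | CC#CCO | starting material
2 | vinylmagnesium chloride | C=C[Mg]Cl | starting material
3 | 4-ethenyl-3-methyl-2,5-dihydro-1,2-oxamagnesole (magnesium chelate) | C=CC1=C(C)[Mg]OC1 | intermediate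
4 | (2Z)-2-ethenyl-3-iodobut-2-en-1-ol | OC/C(C=C)=C(\I)C | intermediate
5 | tert-butyl{[(2Z)-2-ethenyl-3-iodobut-2-en-1-yl]oxy}diphenylsilane | CC(C)(C)[Si](c1ccccc1)(c1ccccc1)OC/C(C=C)=C(\I)C | intermediate
6 | (3E)-3-{[tert-butyl(diphenyl)silyl]oxymethyl}-4-iodopent-3-ene-1,2-diol (racemic at C-2) | CC(C)(C)[Si](c1ccccc1)(c1ccccc1)OC/C(C(O)CO)=C(\I)C | intermediate
7 | (2E)-2-{[tert-butyl(diphenyl)silyl]oxymethyl}-3-iodobut-2-enal | CC(C)(C)[Si](c1ccccc1)(c1ccccc1)OC/C(C=O)=C(\I)C | intermediate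
8 | (2S)-2-hydroxypropanoic acid | C[C@H](O)C(=O)O | starting material
9 | 2,2-dimethylpropanal | CC(C)(C)C=O | starting material
10 | (2S,5S)-2-tert-butyl-5-methyl-1,3-dioxolan-4-one | C[C@@H]1O[C@H](C(C)(C)C)OC1=O | intermediate
11 | lithium (2S)-2-tert-butyl-5-methyl-1,3-dioxol-4-olate | CC1=C(O[Li])O[C@@H](C(C)(C)C)O1 | intermediate
12 | (2S,5R)-2-tert-butyl-5-[(2E)-2-{[tert-butyl(diphenyl)silyl]oxymethyl}-1-hydroxy-3-iodobut-2-en-1-yl]-5-methyl-1,3-dioxolan-4-one (both carbinol epimers) | C[C@]1(C(O)/C(CO[Si](c2ccccc2)(c2ccccc2)C(C)(C)C)=C(\C)I)O[C@H](C(C)(C)C)OC1=O | intermediate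
13 | (2S,5R)-2-tert-butyl-5-[(2E)-2-{[tert-butyl(diphenyl)silyl]oxymethyl}-1-hydroxy-3-iodobut-2-en-1-yl]-5-methyl-1,3-dioxolan-4-ol (epimers at the carbinol and lactol carbons) | C[C@]1(C(O)/C(CO[Si](c2ccccc2)(c2ccccc2)C(C)(C)C)=C(\C)I)O[C@H](C(C)(C)C)OC1O | intermediate
14 | (2E)-1-[(2S,4S)-2-tert-butyl-5-hydroxy-4-methyl-1,3-dioxolan-4-yl]-2-{[tert-butyl(diphenyl)silyl]oxymethyl}-3-iodobut-2-en-1-one (both lactol epimers) | C[C@]1(C(=O)/C(CO[Si](c2ccccc2)(c2ccccc2)C(C)(C)C)=C(\C)I)O[C@H](C(C)(C)C)OC1O | intermediate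
15 | (2S,4R)-2-tert-butyl-4-[(1E)-2-{[tert-butyl(diphenyl)silyl]oxymethyl}-3-iodo-1-(trimethylsilyloxy)buta-1,3-dien-1-yl]-4-methyl-5-(trimethylsilyloxy)-1,3-dioxolane | C=C(I)/C(CO[Si](c1ccccc1)(c1ccccc1)C(C)(C)C)=C(/O[Si](C)(C)C)[C@@]1(C)O[C@H](C(C)(C)C)OC1O[Si](C)(C)C | intermediate
16 | (2S,4R)-2-tert-butyl-4-[(1E)-2-{[tert-butyl(diphenyl)silyl]oxymethyl}-3-iodo-1-(trimethylsilyloxy)buta-1,3-dien-1-yl]-4-methyl-1,3-dioxolan-5-ylium trifluoromethanesulfonate (cyclic oxocarbenium ion) | C=C(I)/C(CO[Si](c1ccccc1)(c1ccccc1)C(C)(C)C)=C(/O[Si](C)(C)C)[C@@]1(C)O[C@H](C(C)(C)C)[O+]=C1.[O-]S(=O)(=O)C(F)(F)F | intermediate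
17 | (2R,3aS,7aS)-2-tert-butyl-5-{[tert-butyl(diphenyl)silyl]oxymethyl}-6-iodo-3a-methyl-7,7a-dihydro-1,3-benzodioxol-4(3aH)-one (cis-fused; tert-butyl cis to the 3a-methyl group) | C[C@]12O[C@H](C(C)(C)C)O[C@H]1CC(I)=C(CO[Si](c3ccccc3)(c3ccccc3)C(C)(C)C)C2=O | intermediate
18 | 3,3-diethoxyprop-1-yne | C#CC(OCC)OCC | starting material
19 | (2R,3aS,7aS)-2-tert-butyl-5-{[tert-butyl(diphenyl)silyl]oxymethyl}-6-(3,3-diethoxyprop-1-yn-1-yl)-3a-methyl-7,7a-dihydro-1,3-benzodioxol-4(3aH)-one | C[C@]12O[C@H](C(C)(C)C)O[C@H]1CC(C#CC(OCC)OCC)=C(CO[Si](c3ccccc3)(c3ccccc3)C(C)(C)C)C2=O | intermediate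
20 | (2R,3aS,7aS)-2-tert-butyl-6-(3,3-diethoxyprop-1-yn-1-yl)-5-(hydroxymethyl)-3a-methyl-7,7a-dihydro-1,3-benzodioxol-4(3aH)-one | C[C@]12O[C@H](C(C)(C)C)O[C@H]1CC(C#CC(OCC)OCC)=C(CO)C2=O | intermediate
21 | 6,7-O-[(R)-2,2-dimethylpropylidene] acetal of (6S,7S)-3-(diethoxymethyl)-6,7-dihydroxy-7-methyl-6,7-dihydro-1H-isochromen-8(5H)-one | C[C@]12O[C@H](C(C)(C)C)O[C@H]1CC3=C(COC(C(OCC)OCC)=C3)C2=O | intermediate
22 | (6S,7S)-6,7-dihydroxy-7-methyl-8-oxo-5,6,7,8-tetrahydro-1H-isochromene-3-carbaldehyde | C[C@]1(O)[C@@H](O)CC2=C(COC(C=O)=C2)C1=O | intermediate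
23 | tert-butyl (triphenylphosphoranylidene)acetate | CC(C)(C)OC(=O)C=P(c1ccccc1)(c1ccccc1)c1ccccc1 | starting material
24 | tert-butyl (2E)-3-[(6S,7S)-6,7-dihydroxy-7-methyl-8-oxo-5,6,7,8-tetrahydro-1H-isochromen-3-yl]prop-2-enoate | C[C@]1(O)[C@@H](O)CC2=C(COC(/C=C/C(=O)OC(C)(C)C)=C2)C1=O | intermediate
25 | 5-methylbenzene-1,2,3-triol | Cc1cc(O)c(O)c(O)c1 | starting material
26 | dichlorodiphenylmethane | ClC(Cl)(c1ccccc1)c1ccccc1 | starting material
27 | 6-methyl-2,2-diphenyl-1,3-benzodioxol-4-ol | Cc1cc(O)c2OC(c3ccccc3)(c3ccccc3)Oc2c1 | intermediate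
28 | 4-hydroxy-6-methyl-2,2-diphenyl-1,3-benzodioxole-5-carbaldehyde | Cc1cc2OC(c3ccccc3)(c3ccccc3)Oc2c(O)c1C=O | intermediate
29 | 4-methoxy-6-methyl-2,2-diphenyl-1,3-benzodioxole-5-carbaldehyde | COc1c(C=O)c(C)cc2OC(c3ccccc3)(c3ccccc3)Oc12 | intermediate
30 | 4-methoxy-6-methyl-2,2-diphenyl-1,3-benzodioxole-5-carboxylic acid | COc1c(C(=O)O)c(C)cc2OC(c3ccccc3)(c3ccccc3)Oc12 | intermediate
31 | 4-methoxy-6-methyl-2,2-diphenyl-1,3-benzodioxole-5-carbonyl chloride | COc1c(C(=O)Cl)c(C)cc2OC(c3ccccc3)(c3ccccc3)Oc12 | intermediate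
32 | (6S,7S)-3-[(1E)-3-tert-butoxy-3-oxoprop-1-en-1-yl]-7-hydroxy-7-methyl-8-oxo-5,6,7,8-tetrahydro-1H-isochromen-6-yl 4-methoxy-6-methyl-2,2-diphenyl-1,3-benzodioxole-5-carboxylate | COc1c(C(=O)O[C@H]3CC4=C(COC(/C=C/C(=O)OC(C)(C)C)=C4)C(=O)[C@@]3(C)O)c(C)cc2OC(c5ccccc5)(c5ccccc5)Oc12 | intermediate
33 | (2E)-3-[(6S,7S)-6-[(3,4-dihydroxy-2-methoxy-6-methylbenzoyl)oxy]-7-hydroxy-7-methyl-8-oxo-5,6,7,8-tetrahydro-1H-isochromen-3-yl]prop-2-enoic acid | COc1c(O)c(O)cc(C)c1C(=O)O[C@H]1CC2=C(COC(/C=C/C(=O)O)=C2)C(=O)[C@@]1(C)O | target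

**Totals and risks**
Total step count: 18. Longest linear sequence: 13 steps (1, 2, 3, 5, 6, 7, 8, 9, 10, 11, 12, 17, 18).

Step 8 (key step). What may go wrong: ionisation at the other acetal centre with loss of 2,2-dimethylpropanal and of the tether, capture of the cation by oxygen instead of carbon, or incomplete γ-enolisation. The fallback sets out from keto lactol 14 and gives up the temporary ring. MgBr2·OEt2 in CH2Cl2 should open the lactol with loss of 2,2-dimethylpropanal to the magnesium chelate of (2S,4E)-4-{[tert-butyl(diphenyl)silyl]oxymethyl}-2-hydroxy-5-iodo-2-methyl-3-oxohex-4-enal F1. Et3N then brings about soft γ-enolisation and a chelation-controlled intramolecular vinylogous aldol addition; the five-membered chelate of the tertiary alkoxide and the aldehyde oxygen holds the two oxygens syn. This should give (5S,6S)-2-{[tert-butyl(diphenyl)silyl]oxymethyl}-5,6-dihydroxy-3-iodo-6-methylcyclohex-2-en-1-one F2. Sonogashira coupling with 18 as in step 9 gives (5S,6S)-2-{[tert-butyl(diphenyl)silyl]oxymethyl}-3-(3,3-diethoxyprop-1-yn-1-yl)-5,6-dihydroxy-6-methylcyclohex-2-en-1-one F3. Bu4NF then gives, through (5S,6S)-3-(3,3-diethoxyprop-1-yn-1-yl)-5,6-dihydroxy-2-(hydroxymethyl)-6-methylcyclohex-2-en-1-one F4, the pyran (6S,7S)-3-(diethoxymethyl)-6,7-dihydroxy-7-methyl-6,7-dihydro-1H-isochromen-8(5H)-one F5. Mild aqueous acid (pyridinium p-toluenesulfonate, acetone/H2O) hydrolyses the diethyl acetal, and the sequence comes back to the route at aldehyde 22.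

Step 10. What may go wrong: 5-exo-dig attack at the proximal alkyne carbon followed by isomerisation to a furan, or base-induced decomposition, competing with the 6-endo conjugate addition. The fallback sets out from alkynyl enone 19 and fixes the regiochemistry intermolecularly. Pyrrolidine (MeCN, rt) should add at the remote alkyne carbon (1,6-aza-Michael addition, no ring-size bias) to give (2R,3aS,7aS)-2-tert-butyl-5-{[tert-butyl(diphenyl)silyl]oxymethyl}-6-[3,3-diethoxy-2-(pyrrolidin-1-yl)prop-1-en-1-yl]-3a-methyl-7,7a-dihydro-1,3-benzodioxol-4(3aH)-one F6. Bu4NF/AcOH frees (2R,3aS,7aS)-2-tert-butyl-6-[3,3-diethoxy-2-(pyrrolidin-1-yl)prop-1-en-1-yl]-5-(hydroxymethyl)-3a-methyl-7,7a-dihydro-1,3-benzodioxol-4(3aH)-one F7. Warming with AcOH in toluene lets the hydroxyl replace pyrrolidine by addition–elimination at the iminium tautomer (6-exo-trig), which closes the pyran and comes back to the route at 21.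

Step 17. What may go wrong: slow acyl transfer from the di-ortho-substituted acyl chloride to the neopentyl-type secondary hydroxyl, so that base-induced retro-aldol opening of ring A or vinylogous β-elimination of the product ester competes. The fallback sets out from diol 24 and acid chloride 31 and activates the alcohol instead of the acyl donor. Bu2SnO (toluene, reflux, water removal) should give the dibutylstannylene acetal tert-butyl (2E)-3-[(6S,7S)-6,7-(dibutylstannanediyldioxy)-7-methyl-8-oxo-5,6,7,8-tetrahydro-1H-isochromen-3-yl]prop-2-enoate F8, in which the secondary oxygen is the nucleophilic one. It is acylated by 31 in CH2Cl2 at rt without amine base, and aqueous work-up comes back to the route at ester 32.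

**Further compounds**
F1 | step 8 | (2S,4E)-4-{[tert-butyl(diphenyl)silyl]oxymethyl}-2-hydroxy-5-iodo-2-methyl-3-oxohex-4-enal | C[C@](O)(C=O)C(=O)/C(CO[Si](c1ccccc1)(c1ccccc1)C(C)(C)C)=C(\C)I
F2 | step 8 | (5S,6S)-2-{[tert-butyl(diphenyl)silyl]oxymethyl}-5,6-dihydroxy-3-iodo-6-methylcyclohex-2-en-1-one | C[C@]1(O)[C@@H](O)CC(I)=C(CO[Si](c2ccccc2)(c2ccccc2)C(C)(C)C)C1=O
F3 | step 8 | (5S,6S)-2-{[tert-butyl(diphenyl)silyl]oxymethyl}-3-(3,3-diethoxyprop-1-yn-1-yl)-5,6-dihydroxy-6-methylcyclohex-2-en-1-one | C[C@]1(O)[C@@H](O)CC(C#CC(OCC)OCC)=C(CO[Si](c2ccccc2)(c2ccccc2)C(C)(C)C)C1=O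
F4 | step 8 | (5S,6S)-3-(3,3-diethoxyprop-1-yn-1-yl)-5,6-dihydroxy-2-(hydroxymethyl)-6-methylcyclohex-2-en-1-one | C[C@]1(O)[C@@H](O)CC(C#CC(OCC)OCC)=C(CO)C1=O
F5 | step 8 | (6S,7S)-3-(diethoxymethyl)-6,7-dihydroxy-7-methyl-6,7-dihydro-1H-isochromen-8(5H)-one | C[C@]1(O)[C@@H](O)CC2=C(COC(C(OCC)OCC)=C2)C1=O
F6 | step 10 | (2R,3aS,7aS)-2-tert-butyl-5-{[tert-butyl(diphenyl)silyl]oxymethyl}-6-[3,3-diethoxy-2-(pyrrolidin-1-yl)prop-1-en-1-yl]-3a-methyl-7,7a-dihydro-1,3-benzodioxol-4(3aH)-one (enamine E/Z mixture) | C[C@]12O[C@H](C(C)(C)C)O[C@H]1CC(C=C(N3CCCC3)C(OCC)OCC)=C(CO[Si](c4ccccc4)(c4ccccc4)C(C)(C)C)C2=O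
F7 | step 10 | (2R,3aS,7aS)-2-tert-butyl-6-[3,3-diethoxy-2-(pyrrolidin-1-yl)prop-1-en-1-yl]-5-(hydroxymethyl)-3a-methyl-7,7a-dihydro-1,3-benzodioxol-4(3aH)-one (enamine E/Z mixture) | C[C@]12O[C@H](C(C)(C)C)O[C@H]1CC(C=C(N3CCCC3)C(OCC)OCC)=C(CO)C2=O
F8 | step 17 | tert-butyl (2E)-3-[(6S,7S)-6,7-(dibutylstannanediyldioxy)-7-methyl-8-oxo-5,6,7,8-tetrahydro-1H-isochromen-3-yl]prop-2-enoate | CCCC[Sn]1(CCCC)O[C@H]2CC3=C(COC(/C=C/C(=O)OC(C)(C)C)=C3)C(=O)[C@@]2(C)O1
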